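The route rests on cutting the C3–C4 bond of ring C. Both carbons are carbonyl-derived (C3 a carbinol, C4 the aryl ketone on ring A) and are already linked through C4a–C8a–O1–C2. A dialdehyde that carries the ring A formyl group and an α-aryloxy aldehyde on the two sides of the O1–C2 ether can therefore be closed reductively. One samarium diiodide pinacol step forms C3–C4, closes ring C and sets the C3 and C4 carbinol centres relative to C2, which is fixed earlier by Mitsunobu inversion of an (S)-mandelate. The precursor is the tri-MOM dialdehyde, used without purification. A C3 silyl ether then allows clean C4 oxidation before global deprotection.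

Key step: step 8

Remark: flavonoid numbering is used (ring C = O1, C2, C3, C4, C4a, C8a; ring A = C4a–C8a; ring B = the 4-hydroxyphenyl group). Geranyl = (2E)-3,7-dimethylocta-2,6-dien-1-yl, MOM = methoxymethyl, TBS = tert-butyldimethylsilyl. 1-Bromo-4-(methoxymethoxy)benzene is assumed to be purchased.

Step 1
Reactants: 1 2,4,6-trihydroxybenzaldehyde; 2 geranyl bromide
Product: 3 3-geranyl-2,4,6-trihydroxybenzaldehyde
Conditions: DBU (1.1 equiv), THF, 0 °C to rt; 1 in slight excess
Reagents that add atoms: none
Why: Base-mediated C-alkylation of a phloroglucinol phenoxide (SN2 at the primary allylic bromide, E alkene retained) is the standard way to C-geranylate acylphloroglucinols; the two free ring carbons of 1 are equivalent, so only over-alkylation and O-alkylation have to be limited.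

Step 2
Reactants: 3 3-geranyl-2,4,6-trihydroxybenzaldehyde
Product: 4 3-geranyl-2-hydroxy-4,6-bis(methoxymethoxy)benzaldehyde
Conditions: MOMCl (2.2 equiv), i-Pr2NEt, CH2Cl2, 0 °C to rt
Reagents that add atoms: chloromethyl methyl ether (MOMCl), COCCl
Why: Williamson-type O-alkylation with MOMCl should take the para hydroxyl and the more accessible ortho hydroxyl, while the 2-OH, hydrogen-bonded to the formyl group and buttressed by the geranyl CH2, stays free as the later O1.

Step 3
Reactants: 5 1-bromo-4-(methoxymethoxy)benzene; 6 dimethyl oxalate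
Product: 8 methyl 2-[4-(methoxymethoxy)phenyl]-2-oxoacetate, via Grignard reagent 7 (not isolated)
Conditions: Mg, THF, rt; then (CO2Me)2 (2 equiv), THF, −78 °C; aqueous work-up
Reagents that add atoms: none
Why: Grignard acylation: the aryl Grignard reagent adds once to an excess of the diester at −78 °C because the magnesium hemiketal alkoxide does not collapse until work-up, which is the usual route to aryl glyoxylates.

Step 4
Reactants: 8 methyl 2-[4-(methoxymethoxy)phenyl]-2-oxoacetate
Product: 9 methyl (S)-2-hydroxy-2-[4-(methoxymethoxy)phenyl]acetate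
Conditions: RuCl[(R,R)-TsDPEN](p-cymene) (1 mol %), HCO2H–Et3N (5:2), DMF, rt
Reagents that add atoms: none
Why: Noyori–Ikariya asymmetric transfer hydrogenation delivers hydride from Ru–H and a proton from N–H to one face of the aryl ketone, and the (R,R)-ligand is chosen because, with the aryl group in the CH/π pocket as for aryl ketones, it should give the (S)-carbinol that the later inversion requires.

Step 5
Reactants: 4 3-geranyl-2-hydroxy-4,6-bis(methoxymethoxy)benzaldehyde; 9 methyl (S)-2-hydroxy-2-[4-(methoxymethoxy)phenyl]acetate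
Product: 10 methyl (2R)-2-[2-formyl-6-geranyl-3,5-bis(methoxymethoxy)phenoxy]-2-[4-(methoxymethoxy)phenyl]acetate
Conditions: PPh3, DIAD, toluene, 0 °C to rt
Reagents that add atoms: none
Why: Mitsunobu etherification: the acidic salicylaldehyde-type phenol displaces the oxyphosphonium group by SN2 with inversion, turning the (S)-carbinol into the (R)-configured C2, and the adjacent ester suppresses ionisation so that the electron-rich aryl group does not open an SN1 path.

Step 6
Reactants: 10 methyl (2R)-2-[2-formyl-6-geranyl-3,5-bis(methoxymethoxy)phenoxy]-2-[4-(methoxymethoxy)phenyl]acetate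
Product: 11 (2R)-2-[6-geranyl-2-(hydroxymethyl)-3,5-bis(methoxymethoxy)phenoxy]-2-[4-(methoxymethoxy)phenyl]ethan-1-ol
Conditions: i-Bu2AlH (5 equiv), CH2Cl2, −78 to 0 °C; aq. potassium sodium tartrate
Reagents that add atoms: none
Why: Hydride reduction with a non-basic aluminium hydride converts the aryl aldehyde and the ester into the two primary alcohols without enolising the α-aryloxy ester, so C2 is untouched, and MOM ethers and alkenes are inert.

Step 7
Reactants: 11 (2R)-2-[6-geranyl-2-(hydroxymethyl)-3,5-bis(methoxymethoxy)phenoxy]-2-[4-(methoxymethoxy)phenyl]ethan-1-ol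
Product: 12 3-geranyl-4,6-bis(methoxymethoxy)-2-{(1R)-1-[4-(methoxymethoxy)phenyl]-2-oxoethoxy}benzaldehyde (the dialdehyde)
Conditions: Dess–Martin periodinane (2.6 equiv), NaHCO3, CH2Cl2, 0 °C; filtered cold, used crude at once
Reagents that add atoms: none
Why: Dess–Martin oxidation turns both primary alcohols into aldehydes under buffered, amine-free conditions, which avoids the base-induced enolisation of the α-aryl-α-aryloxy aldehyde that would scramble C2; the dialdehyde is not chromatographed.

Step 8
Reactants: 12 3-geranyl-4,6-bis(methoxymethoxy)-2-{(1R)-1-[4-(methoxymethoxy)phenyl]-2-oxoethoxy}benzaldehyde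
Product: 13 (2R,3S,4S)-8-geranyl-5,7-bis(methoxymethoxy)-2-[4-(methoxymethoxy)phenyl]-3,4-dihydro-2H-chromene-3,4-diol (2,3-trans-3,4-cis)
Conditions: SmI2 (2.5 equiv, 0.1 M in THF), THF, −78 °C, slow addition of 12 at high dilution; then pH 7 aqueous quench; Et3N-deactivated silica
Reagents that add atoms: none
Why: Single-electron transfer from divalent samarium to the conjugated ring A aldehyde gives a samarium-bound ketyl at C4 that attacks the carbon of the samarium-coordinated C3 aldehyde, and a second equivalent reduces the resulting oxygen radical to the trivalent samarium diolate, which water releases as the diol. The closest known reaction type is the SmI2 intramolecular pinacol cyclisation of 1,6-dialdehydes to cis-cyclohexane-1,2-diols. Ring C closes in the 6-exo-trig mode (C4 ketyl carbon onto the C3 carbonyl carbon, carbonyl oxygen outside the new ring). C4 is set cis to C3 because one trivalent samarium bridges both oxygens in the bond-forming transition state; C3 is set trans to C2 because the chair-like transition state keeps the C2 aryl group equatorial and turns the C3–O bond anti to the C2–O1 bond. The step needs ring closure to outrun both enolisation at C2 and a second reduction at C3 that would expel the ortho-formyl aryloxide; the more easily reduced aryl aldehyde, the absence of HMPA or base, high dilution and −78 °C should secure this.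

Step 9
Reactants: 13 (2R,3S,4S)-8-geranyl-5,7-bis(methoxymethoxy)-2-[4-(methoxymethoxy)phenyl]-3,4-dihydro-2H-chromene-3,4-diol
Product: 14 (2R,3S,4S)-3-[(tert-butyldimethylsilyl)oxy]-8-geranyl-5,7-bis(methoxymethoxy)-2-[4-(methoxymethoxy)phenyl]-3,4-dihydro-2H-chromen-4-ol
Conditions: TBSCl (1.2 equiv), imidazole, DMF, 0 °C
Reagents that add atoms: tert-butyldimethylsilyl chloride (TBSCl), CC(C)(C)[Si](C)(C)Cl
Why: Regioselective silylation governed by access: the C3 hydroxyl is equatorial and non-benzylic, whereas the C4 hydroxyl is pseudo-axial and shielded by the peri C5 methoxymethoxy group, so mono-silylation at O3 is expected and the later oxidation cannot cleave the glycol.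

Step 10
Reactants: 14 (2R,3S,4S)-3-[(tert-butyldimethylsilyl)oxy]-8-geranyl-5,7-bis(methoxymethoxy)-2-[4-(methoxymethoxy)phenyl]-3,4-dihydro-2H-chromen-4-ol
Product: 15 (2R,3R)-3-[(tert-butyldimethylsilyl)oxy]-8-geranyl-5,7-bis(methoxymethoxy)-2-[4-(methoxymethoxy)phenyl]-2,3-dihydro-4H-chromen-4-one
Conditions: Dess–Martin periodinane (1.5 equiv), NaHCO3, CH2Cl2, rt
Reagents that add atoms: none
Why: Dess–Martin oxidation of the only free (benzylic) alcohol gives the aryl ketone under neutral conditions; with O3 silylated neither glycol cleavage nor over-oxidation to the flavonol is possible, and C2 and C3 are untouched.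

Step 11
Reactants: 15 (2R,3R)-3-[(tert-butyldimethylsilyl)oxy]-8-geranyl-5,7-bis(methoxymethoxy)-2-[4-(methoxymethoxy)phenyl]-2,3-dihydro-4H-chromen-4-one
Product: 16 (2R,3R)-8-geranyl-3,5,7-trihydroxy-2-(4-hydroxyphenyl)-2,3-dihydro-4H-chromen-4-one (target, CNP0187235.1)
Conditions: HCl (3 M in MeOH), 40 °C, stopped at full conversion
Reagents that add atoms: none
Why: Acid-catalysed transacetalisation to methanol removes the three MOM groups and methanolysis cleaves the secondary TBS ether in the same pot; the trans-dihydroflavonol has no acid-labile stereocentre and the short, mild exposure should spare the geranyl alkenes.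

Compound list
1 | 2,4,6-trihydroxybenzaldehyde | O=Cc1c(O)cc(O)cc1O | starting material
2 | geranyl bromide, (2E)-1-bromo-3,7-dimethylocta-2,6-diene | CC(C)=CCC/C(C)=C/CBr | starting material
3 | 3-geranyl-2,4,6-trihydroxybenzaldehyde | CC(C)=CCC/C(C)=C/Cc1c(O)cc(O)c(C=O)c1O | intermediate
4 | 3-geranyl-2-hydroxy-4,6-bis(methoxymethoxy)benzaldehyde | CC(C)=CCC/C(C)=C/Cc1c(OCOC)cc(OCOC)c(C=O)c1O | intermediate
5 | 1-bromo-4-(methoxymethoxy)benzene | COCOc1ccc(Br)cc1 | starting material
6 | dimethyl oxalate | COC(=O)C(=O)OC | starting material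
7 | [4-(methoxymethoxy)phenyl]magnesium bromide | COCOc1ccc([Mg]Br)cc1 | intermediate
8 | methyl 2-[4-(methoxymethoxy)phenyl]-2-oxoacetate | COCOc1ccc(C(=O)C(=O)OC)cc1 | intermediate
9 | methyl (S)-2-hydroxy-2-[4-(methoxymethoxy)phenyl]acetate | COC(=O)[C@@H](O)c1ccc(OCOC)cc1 | intermediate
10 | methyl (2R)-2-[2-formyl-6-geranyl-3,5-bis(methoxymethoxy)phenoxy]-2-[4-(methoxymethoxy)phenyl]acetate | CC(C)=CCC/C(C)=C/Cc1c(OCOC)cc(OCOC)c(C=O)c1O[C@H](c1ccc(OCOC)cc1)C(=O)OC | intermediate
11 | (2R)-2-[6-geranyl-2-(hydroxymethyl)-3,5-bis(methoxymethoxy)phenoxy]-2-[4-(methoxymethoxy)phenyl]ethan-1-ol | CC(C)=CCC/C(C)=C/Cc1c(OCOC)cc(OCOC)c(CO)c1O[C@H](c1ccc(OCOC)cc1)CO | intermediate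
12 | 3-geranyl-4,6-bis(methoxymethoxy)-2-{(1R)-1-[4-(methoxymethoxy)phenyl]-2-oxoethoxy}benzaldehyde | CC(C)=CCC/C(C)=C/Cc1c(OCOC)cc(OCOC)c(C=O)c1O[C@H](c1ccc(OCOC)cc1)C=O | intermediate
13 | (2R,3S,4S)-8-geranyl-5,7-bis(methoxymethoxy)-2-[4-(methoxymethoxy)phenyl]-3,4-dihydro-2H-chromene-3,4-diol | CC(C)=CCC/C(C)=C/Cc1c(OCOC)cc(OCOC)c2c1O[C@H](c1ccc(OCOC)cc1)[C@@H](O)[C@H]2O | intermediate
14 | (2R,3S,4S)-3-[(tert-butyldimethylsilyl)oxy]-8-geranyl-5,7-bis(methoxymethoxy)-2-[4-(methoxymethoxy)phenyl]-3,4-dihydro-2H-chromen-4-ol | CC(C)=CCC/C(C)=C/Cc1c(OCOC)cc(OCOC)c2c1O[C@H](c1ccc(OCOC)cc1)[C@@H](O[Si](C)(C)C(C)(C)C)[C@H]2O | intermediate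
15 | (2R,3R)-3-[(tert-butyldimethylsilyl)oxy]-8-geranyl-5,7-bis(methoxymethoxy)-2-[4-(methoxymethoxy)phenyl]-2,3-dihydro-4H-chromen-4-one | CC(C)=CCC/C(C)=C/Cc1c(OCOC)cc(OCOC)c2c1O[C@H](c1ccc(OCOC)cc1)[C@@H](O[Si](C)(C)C(C)(C)C)C2=O | intermediate
16 | (2R,3R)-8-geranyl-3,5,7-trihydroxy-2-(4-hydroxyphenyl)-2,3-dihydro-4H-chromen-4-one | CC(C)=CCC/C(C)=C/Cc1c(O)cc(O)c2c1O[C@H](c1ccc(O)cc1)[C@@H](O)C2=O | target

Total step count: 11. Longest linear sequence: 9 steps (steps 1, 2, 5–11; the branch through steps 3 and 4 is equally long).

Steps most likely to fail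

Step 8. A second electron may reach the C3 carbonyl before the C3–C4 bond forms, so that the ortho-formyl aryloxide is expelled from C2, or the ketyl may add to the other face of the C3 aldehyde. The fallback sets out from 12 and returns at 13, and closes the ring by a neutral tin hydride radical chain instead of by electron transfer. Bu3SnH (2 equiv) with Et3B/air in toluene at room temperature adds a tributylstannyl radical to the oxygen of the ring A aldehyde. The O-stannyl ketyl attacks the C3 aldehyde carbon in the same 6-exo sense, and the oxygen radical formed takes a hydrogen atom from Bu3SnH. This should give the O4-tributylstannyl ether F1 of the cis-diol, which aqueous KF and silica gel hydrolyse to 13. No radical anion, carbanion or basic alkoxide is present, so neither aryloxide expulsion nor C2 enolisation has an easy path. Tin hydride pinacol cyclisation of 1,5- and 1,6-dicarbonyl compounds to cis-diols is known chemistry.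

Step 5. Substitution at the di-ortho-substituted, hydrogen-bonded phenol may be slow, so that the activated mandelate is consumed by elimination or by alkylating the hydrazide, or ionises and erodes the C2 configuration. The fallback sets out from 8 and 4 and returns at 10, and makes the O1–C2 bond by carbene O–H insertion, the stereocentre being set by the catalyst and not by inversion. Keto ester 8 is condensed with TsNHNH2 (MeOH, rt) to the tosylhydrazone methyl 2-[4-(methoxymethoxy)phenyl]-2-(2-tosylhydrazinylidene)acetate F2. DBU in CH2Cl2 converts F2 (Bamford–Stevens reaction) into methyl 2-diazo-2-[4-(methoxymethoxy)phenyl]acetate F3. Slow addition of F3 to phenol 4 with PdCl2(PhCN)2, a chiral spiro-bis(oxazoline) ligand (enantiomer chosen for the R product) and Na[B(3,5-(CF3)2C6H3)4] in CHCl3 should give 10. Enantioselective insertion of α-aryl-α-diazoacetates into phenol O–H bonds under divalent palladium catalysis is known, and O–H insertion is much faster than cyclopropanation of the trisubstituted geranyl alkenes.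

Step 9. Regiocontrol may be lost through silylation at O4 or at both oxygens, or through migration of silicon between the cis oxygens. The fallback sets out from 13 and returns at 16; it omits the protecting group and dehydrogenates C4 directly. DDQ (1.1 equiv) in CH2Cl2–pH 7 buffer at 0 °C abstracts hydride from C4–H, which is benzylic to a ring carrying ortho and para oxygen donors, and should leave the non-benzylic C3 carbinol alone without glycol cleavage. This gives (2R,3R)-8-geranyl-3-hydroxy-5,7-bis(methoxymethoxy)-2-[4-(methoxymethoxy)phenyl]-2,3-dihydro-4H-chromen-4-one F4, which the conditions of step 11 convert to 16. Selective DDQ oxidation of electron-rich benzylic alcohols in 1-aryl-1,2-diols is known.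

Further compounds
F1 | step 8 | (2R,3R,4S)-8-geranyl-5,7-bis(methoxymethoxy)-2-[4-(methoxymethoxy)phenyl]-4-[(tributylstannyl)oxy]-3,4-dihydro-2H-chromen-3-ol (O4-tributylstannyl ether of 13) | CC(C)=CCC/C(C)=C/Cc1c(OCOC)cc(OCOC)c2c1O[C@H](c1ccc(OCOC)cc1)[C@@H](O)[C@H]2O[Sn](CCCC)(CCCC)CCCC
F2 | step 5 | methyl 2-[4-(methoxymethoxy)phenyl]-2-(2-tosylhydrazinylidene)acetate | COCOc1ccc(C(=NNS(=O)(=O)c2ccc(C)cc2)C(=O)OC)cc1
F3 | step 5 | methyl 2-diazo-2-[4-(methoxymethoxy)phenyl]acetate | COCOc1ccc(C(=[N+]=[N-])C(=O)OC)cc1
F4 | step 9 | (2R,3R)-8-geranyl-3-hydroxy-5,7-bis(methoxymethoxy)-2-[4-(methoxymethoxy)phenyl]-2,3-dihydro-4H-chromen-4-one | CC(C)=CCC/C(C)=C/Cc1c(OCOC)cc(OCOC)c2c1O[C@H](c1ccc(OCOC)cc1)[C@@H](O)C2=O
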